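Slowness is the issue in these flasks: L grew steadily in Friday's flask, to 32% at 10.0 h, so the useful measure is the clearance time, the hours the charged Z would need at that steady pace of L.

| setting | Wednesday's | Friday's | Sunday's | flask |
|---|---|---|---|---|
| Z | 0.93 M | 0.93 M | 0.93 M | 0.93 M |
| E | 0.56 M | 0.84 M | 1.12 M | 1.12 M |
| D | 20 mM | 20 mM | 10 mM | 20 mM |
| remark | run made earlier | run made earlier | run made earlier |  |
| time |  |  |  | 10 h |

| run | time / h | L / % | Z / % |
|---|---|---|---|
| Wednesday's | 1.33 | 3 | 98 |
| Wednesday's | 3.00 | 6 | 93 |
| Wednesday's | 4.00 | 12 | 88 |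
| Wednesday's | 6.00 | 17 | 78 |
| Wednesday's | 8.00 | 21 | 73 |
| Wednesday's | 10.0 | 26 | 71 |
| Friday's | 0.500 | 1 | 96 |
| Friday's | 1.50 | 5 | 92 |
| Friday's | 3.00 | 11 | 86 |
| Friday's | 4.00 | 15 | 81 |
| Friday's | 6.00 | 22 | 75 |
| Friday's | 8.00 | 30 | 66 |
| Friday's | 10.0 | 32 | 66 |
| Sunday's | 0.833 | 0 | 95 |
| Sunday's | 1.50 | 5 | 91 |
| Sunday's | 3.00 | 9 | 90 |
| Sunday's | 5.00 | 16 | 83 |
| Sunday's | 10.0 | 39 | 68 |

(readings scatter by 2 percentage points)

- given per volume of solution although it is solid: Z
- at the start none of Z is in solution

- alpha: doubling the dissolution coefficient of Z, all else as stated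
- zeta: doubling the amount of E, all else as stated
- gamma: doubling the solubility of Z, all else as stated
- epsilon: doubling the amount of D, all else as stated

1. L at 10 h, in percent of the Z charged
2. the change that raises the amount of L at 10 h, in percent of the Z charged most ("none" if none brings more than 2 percentage points) (alpha / zeta / gamma / epsilon / none)
3. amount of L at 10 h, in percent of the Z charged, after alpha

My own estimate works in logarithms. Between Wednesday's and Friday's flasks, which differ in cE, L at 10 h rises with a log-log slope, the apparent order, of 0.512, a reading that carries the scatter. Wednesday's and Sunday's flasks share one product cE·cD and end with Z at 71% and 68%, so I apply this order to that product, although Sunday's L of 39% stands apart. Friday's clearance time, scaled to the flask's cE, becomes 27.0 h, which gives 37.0% of L at 10 h.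

The forecast, whose early rates suggest that “dissolution and reaction act in series”, gives 37% (33% to 43%), names gamma as best, and puts L after alpha at 49% (40% to 58%).

The flask gives 40.5%; gamma is best, adding 31 percentage points, and alpha gives 58.8%, above the forecast's range.

    Q + E + D → L + D, rate k1*[Q]*[E]*[D]/(1 + ([Q]/sat1)) (0.0969 M, k = 4.20 M⁻² min⁻¹)
    Z ⇌ Q, rate k2*(cs2 - [Q]) while solid is left; crystals form when [Q] > cs2 (solubility = 33.0 mM, k = 0.0268 min⁻¹)

The flask's own clearance time is 24.7 h, shorter than the reckoned 27.0 h. Carried with the order 0.512 to a neighbour flask with 0.0050 M of D, it becomes 50.2 h, which gives 19.9% of L against the simulated 21.9%. The flask is not at rest at 10 h, with Z at 58.3% and L at 40.5%. Ten times that time, 4.05 clearance times, adds 59 points of L, bringing L to 100% and Z to 0%, with E at 17.0% of its charge.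

(The runs are calculated for an exercise, noise included.)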